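## Retrosynthetic overview

1. The lactone oxygen O-2 sits on C-3, a carbon of the 12-membered ring that carries one methyl group. This O–C(CH3) unit is the Markovnikov adduct of a carboxylic acid and a terminal alkyne, so the O-2–C-3 bond is cut back to an ω-alkynyl benzoic acid. Forward, a 12-exo-dig hydro-oxycarbonylation closes the macrolactone as an exo-methylene enol ester, and asymmetric hydrogenation of C-3=CH2 then sets the (3R) centre.
2. The nine-carbon chain is cut at the benzylic C–C bond: lateral alkylation of an o-toluic acid dianion with a silyl-protected ω-bromoalkyne. The carboxyl group comes from bromination, lithiation and CO2.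
3. The cis-fused pyran/tetrahydrofuran ketal (three stereocentres) is cut at the aryl O–C(ketal) and ArCH2–C bonds: hetero-Diels–Alder reaction of an o-quinone methide with (S)-3,5-dimethyl-2,3-dihydrofuran, itself made by an Evans propargylation.
4. Order of ring formation: tetrahydrofuran ring (as the dihydrofuran), pyran ring (ketal), then the 12-membered lactone. The benzene ring is bought.

Key step: step 12

Remark on the chemistry: the macrolide is numbered as in lasiodiplodin (C-1 lactone carbonyl, O-2, C-3 methyl-bearing carbon); the ketal unit is numbered as a furo[2,3-b]chromene (O-1, C-2, C-3, C-3a, C-4, C-4a to C-8a, O-9, C-9a).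

## Route

Step 1
Reactants: 1 (R)-4-benzyl-3-propionyloxazolidin-2-one; 2 3-bromoprop-1-yne
Product: 4 (R)-4-benzyl-3-[(S)-2-methylpent-4-ynoyl]oxazolidin-2-one, via sodium enolate 3 (not isolated)
Conditions: NaN(SiMe3)2 (1.1 equiv), THF, −78 °C; then 2 (3 equiv), −78 to −40 °C
Reagents that add atoms: none
Why: Evans asymmetric alkylation, in which the chelated (Z)-enolate is attacked on the face opposite the benzyl group of the auxiliary, which sets the (S)-configured methyl-bearing carbon that becomes C-3 of the ketal unit.

Step 2
Reactants: 4 (R)-4-benzyl-3-[(S)-2-methylpent-4-ynoyl]oxazolidin-2-one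
Product: 5 (S)-2-methylpent-4-yn-1-ol
Conditions: LiBH4 (1.2 equiv), H2O (1.2 equiv), Et2O, 0 °C
Reagents that add atoms: none
Why: Reductive cleavage of the N-acyl oxazolidinone by borohydride should give the primary alcohol without touching the α-stereocentre and release the auxiliary for recovery.

Step 3
Reactants: 5 (S)-2-methylpent-4-yn-1-ol
Product: 7 (S)-3,5-dimethyl-2,3-dihydrofuran, via exocyclic enol ether 6 (not isolated)
Conditions: NaNH2 (5 mol %), neat, 110 °C, product distilled from the flask
Reagents that add atoms: none
Why: Base-catalysed 5-exo-dig cycloisomerisation of the alkoxide onto the alkyne followed by base-mediated migration of the exocyclic double bond into the ring, a known preparation of this type of dihydrofuran in which the stereocentre is not involved.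

Step 4
Reactants: 8 2,4-dihydroxy-6-methylbenzaldehyde
Product: 9 2-hydroxy-4-methoxy-6-methylbenzaldehyde
Conditions: MeI (1.05 equiv), K2CO3 (1.0 equiv), acetone, rt
Reagents that add atoms: iodomethane, CI
Why: Williamson etherification, selective for the 4-hydroxyl because the 2-hydroxyl is held in a hydrogen bond to the aldehyde and is much less nucleophilic.

Step 5
Reactants: 9 2-hydroxy-4-methoxy-6-methylbenzaldehyde
Product: 10 2-[(dimethylamino)methyl]-5-methoxy-3-methylphenol
Conditions: Me2NH (2 M in THF, 2 equiv), NaBH(OAc)3 (1.5 equiv), ClCH2CH2Cl, rt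
Reagents that add atoms: dimethylamine, CNC
Why: Reductive amination converts the formyl carbon, which already occupies the correct ring position, into the aminomethyl group, so the regiochemistry of the o-quinone methide precursor is unambiguous.

Step 6
Reactants: 10 2-[(dimethylamino)methyl]-5-methoxy-3-methylphenol; 7 (S)-3,5-dimethyl-2,3-dihydrofuran
Product: 13 (3S,3aS,9aS)-7-methoxy-3,5,9a-trimethyl-2,3,3a,9a-tetrahydro-4H-furo[2,3-b]chromene, via ammonium iodide 11 (not isolated), via o-quinone methide 12 (not isolated)
Conditions: MeI (1.1 equiv), 7 (2.5 equiv), PhMe, rt then 90 °C, sealed tube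
Reagents that add atoms: none
Why: Quaternisation and thermal loss of trimethylamine give the o-quinone methide, which the enol ether traps in an inverse-electron-demand hetero-Diels–Alder reaction (methylene to the enol β-carbon, oxygen to the oxocarbenium carbon); the suprafacial addition makes the ketal cis-fused and the C-3 methyl group of 7 sends the heterodiene to the opposite face, which sets C-3a and C-9a.

Step 7
Reactants: 13 (3S,3aS,9aS)-7-methoxy-3,5,9a-trimethyl-2,3,3a,9a-tetrahydro-4H-furo[2,3-b]chromene
Product: 14 (3S,3aS,9aS)-6-bromo-7-methoxy-3,5,9a-trimethyl-2,3,3a,9a-tetrahydro-4H-furo[2,3-b]chromene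
Conditions: NBS (1.05 equiv), MeCN, 0 °C
Reagents that add atoms: N-bromosuccinimide, O=C1CCC(=O)N1Br
Why: Electrophilic aromatic bromination should go to C-6, para to the ring oxygen O-9 and ortho to the methoxy group, in preference to the position between the two oxygens, as is usual for 3,5-dialkoxytoluenes.

Step 8
Reactants: 14 (3S,3aS,9aS)-6-bromo-7-methoxy-3,5,9a-trimethyl-2,3,3a,9a-tetrahydro-4H-furo[2,3-b]chromene
Product: 16 (3S,3aS,9aS)-7-methoxy-3,5,9a-trimethyl-2,3,3a,9a-tetrahydro-4H-furo[2,3-b]chromene-6-carboxylic acid, via aryllithium 15 (not isolated)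
Conditions: n-BuLi (1.1 equiv), THF, −78 °C; CO2 (g), −78 °C to rt; cold 1 M HCl to pH 3
Reagents that add atoms: carbon dioxide, O=C=O
Why: Bromine–lithium exchange and carboxylation of the aryllithium install the future lactone carbonyl between the methoxy and methyl groups, and the ketal is inert to the organolithium.

Step 9
Reactants: 17 ethynyltrimethylsilane; 18 1,6-dibromohexane
Product: 20 (8-bromooct-1-yn-1-yl)trimethylsilane, via lithium acetylide 19 (not isolated)
Conditions: n-BuLi (1.0 equiv), THF, −78 °C; then 18 (3 equiv), DMPU, −78 °C to rt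
Reagents that add atoms: none
Why: SN2 alkylation of the lithium acetylide with an excess of the dibromide should stop at mono-substitution, a standard way to ω-bromo silylalkynes.

Step 10
Reactants: 16 (3S,3aS,9aS)-7-methoxy-3,5,9a-trimethyl-2,3,3a,9a-tetrahydro-4H-furo[2,3-b]chromene-6-carboxylic acid; 20 (8-bromooct-1-yn-1-yl)trimethylsilane
Product: 22 (3S,3aS,9aS)-7-methoxy-3,9a-dimethyl-5-[9-(trimethylsilyl)non-8-yn-1-yl]-2,3,3a,9a-tetrahydro-4H-furo[2,3-b]chromene-6-carboxylic acid, via dilithio dianion 21 (not isolated)
Conditions: LiN(iPr)2 (2.2 equiv), THF, −78 to 0 °C; then 20 (1.2 equiv), −78 °C to rt; cold 1 M HCl to pH 3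
Reagents that add atoms: none
Why: Lateral lithiation of the o-toluic acid (the carboxylate stabilises the benzylic anion of the only ortho methyl group) and SN2 alkylation of the dianion with the primary bromide extend the methyl group to the nine-carbon chain and leave no ester to hydrolyse later.

Step 11
Reactants: 22 (3S,3aS,9aS)-7-methoxy-3,9a-dimethyl-5-[9-(trimethylsilyl)non-8-yn-1-yl]-2,3,3a,9a-tetrahydro-4H-furo[2,3-b]chromene-6-carboxylic acid
Product: 23 (3S,3aS,9aS)-7-methoxy-3,9a-dimethyl-5-(non-8-yn-1-yl)-2,3,3a,9a-tetrahydro-4H-furo[2,3-b]chromene-6-carboxylic acid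
Conditions: K2CO3 (2 equiv), MeOH, rt; cold 1 M HCl to pH 3
Reagents that add atoms: none
Why: Methoxide-mediated protodesilylation of the alkynylsilane frees the terminal alkyne, and nothing else in the molecule is base-labile.

Step 12
Reactants: 23 (3S,3aS,9aS)-7-methoxy-3,9a-dimethyl-5-(non-8-yn-1-yl)-2,3,3a,9a-tetrahydro-4H-furo[2,3-b]chromene-6-carboxylic acid
Product: 24 3-demethyl-3-methylidene-lasiodiplactone A (12-membered exo-methylene enol lactone fused to the tricyclic ketal)
Conditions: [RuCl2(p-cymene)]2 (5 mol %), P(2-furyl)3 (10 mol %), Na2CO3 (20 mol %), PhMe, 80 °C, 23 added by syringe pump over 12 h (final 2 mM)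
Reagents that add atoms: none
Why: Proposed new method: the carboxylate of 23 binds the divalent ruthenium centre of a RuCl(O2CAr)(p-cymene)(P(2-furyl)3)-type complex, the terminal alkyne is activated as its π-complex, the carboxylate oxygen adds to the internal alkyne carbon (Markovnikov) and the alkenyl–ruthenium bond is protonated by a second acid molecule, which forms the O-2–C-3 bond and regenerates the carboxylate complex. The closest known reaction types are the ruthenium-catalysed intermolecular Markovnikov addition of carboxylic acids to terminal alkynes giving 1-alkylvinyl esters, the cycloisomerisation of alkynoic acids to five- to seven-membered exo-alkylidene lactones, and the rhodium-catalysed macrolactonisation of ω-alkynyl acids to endocyclic enol esters; a 12-membered exo-methylene lactone has not been made this way. The one ring formed, the 12-membered benzolactone, closes in the 12-exo-dig mode. No stereocentre is created: C-3 leaves the step trigonal and is set in step 13. The step needs Markovnikov addition over anti-Markovnikov addition (13-endo, through a vinylidene) and ring closure over oligomerisation; the first is secured by the furylphosphine/carbonate combination that disfavours the vinylidene path and by the terminal alkyne, the second by slow addition into a dilute solution and by the two ortho substituents that twist the carboxylate out of the arene plane toward the chain. The ketal, the aryl ether and the arene should be inert to the weakly basic medium.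

Step 13
Reactants: 24 3-demethyl-3-methylidene-lasiodiplactone A
Product: 25 lasiodiplactone A
Conditions: [Rh(cod)((R,R)-Et-DuPhos)]BF4 (2 mol %), H2 (5 bar), CH2Cl2, rt
Reagents that add atoms: none
Why: Asymmetric hydrogenation of a 1-alkylvinyl ester, a known substrate class for monovalent rhodium bisphospholane catalysts, in which the ester carbonyl and the exocyclic double bond chelate the metal and the ligand should direct hydrogen to the Si face of C-3 (catalyst control, the ketal stereocentres being remote) to set the (3R) centre; the sense of induction is to be confirmed in a first run and the ligand antipode is at hand.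

## Compound list

1 | (R)-4-benzyl-3-propionyloxazolidin-2-one | CCC(=O)N1[C@H](Cc2ccccc2)COC1=O | starting material
2 | 3-bromoprop-1-yne | C#CCBr | starting material
3 | sodium (Z)-enolate of 1 | C/C=C(\[O-])N1[C@H](Cc2ccccc2)COC1=O.[Na+] | intermediate
4 | (R)-4-benzyl-3-[(S)-2-methylpent-4-ynoyl]oxazolidin-2-one | C#CC[C@H](C)C(=O)N1[C@H](Cc2ccccc2)COC1=O | intermediate
5 | (S)-2-methylpent-4-yn-1-ol | C#CC[C@H](C)CO | intermediate
6 | (S)-4-methyl-2-methylideneoxolane | C=C1C[C@H](C)CO1 | intermediate
7 | (S)-3,5-dimethyl-2,3-dihydrofuran | CC1=C[C@H](C)CO1 | intermediate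
8 | 2,4-dihydroxy-6-methylbenzaldehyde | Cc1cc(O)cc(O)c1C=O | starting material
9 | 2-hydroxy-4-methoxy-6-methylbenzaldehyde | COc1cc(C)c(C=O)c(O)c1 | intermediate
10 | 2-[(dimethylamino)methyl]-5-methoxy-3-methylphenol | CN(C)Cc1c(C)cc(OC)cc1O | intermediate
11 | 1-(2-hydroxy-4-methoxy-6-methylphenyl)-N,N,N-trimethylmethanaminium iodide | C[N+](C)(C)Cc1c(C)cc(OC)cc1O.[I-] | intermediate
12 | 3-methoxy-5-methyl-6-methylidenecyclohexa-2,4-dien-1-one (o-quinone methide) | C=C1C(C)=CC(OC)=CC1=O | intermediate
13 | (3S,3aS,9aS)-7-methoxy-3,5,9a-trimethyl-2,3,3a,9a-tetrahydro-4H-furo[2,3-b]chromene | COc1cc2c(c(C)c1)C[C@H]1[C@H](C)CO[C@@]1(C)O2 | intermediate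
14 | (3S,3aS,9aS)-6-bromo-7-methoxy-3,5,9a-trimethyl-2,3,3a,9a-tetrahydro-4H-furo[2,3-b]chromene | COc1cc2c(c(C)c1Br)C[C@H]1[C@H](C)CO[C@@]1(C)O2 | intermediate
15 | 6-lithio derivative of 13 (aryllithium) | COc1cc2c(c(C)c1[Li])C[C@H]1[C@H](C)CO[C@@]1(C)O2 | intermediate
16 | (3S,3aS,9aS)-7-methoxy-3,5,9a-trimethyl-2,3,3a,9a-tetrahydro-4H-furo[2,3-b]chromene-6-carboxylic acid | COc1cc2c(c(C)c1C(=O)O)C[C@H]1[C@H](C)CO[C@@]1(C)O2 | intermediate
17 | ethynyltrimethylsilane | C#C[Si](C)(C)C | starting material
18 | 1,6-dibromohexane | BrCCCCCCBr | starting material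
19 | lithium (trimethylsilyl)acetylide | [Li]C#C[Si](C)(C)C | intermediate
20 | (8-bromooct-1-yn-1-yl)trimethylsilane | C[Si](C)(C)C#CCCCCCCBr | intermediate
21 | dilithio dianion of 16 (lithium carboxylate, benzylic lithium at the C-5 methyl group) | COc1cc2c(c(C[Li])c1C(=O)O[Li])C[C@H]1[C@H](C)CO[C@@]1(C)O2 | intermediate
22 | (3S,3aS,9aS)-7-methoxy-3,9a-dimethyl-5-[9-(trimethylsilyl)non-8-yn-1-yl]-2,3,3a,9a-tetrahydro-4H-furo[2,3-b]chromene-6-carboxylic acid | COc1cc2c(c(CCCCCCCC#C[Si](C)(C)C)c1C(=O)O)C[C@H]1[C@H](C)CO[C@@]1(C)O2 | intermediate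
23 | (3S,3aS,9aS)-7-methoxy-3,9a-dimethyl-5-(non-8-yn-1-yl)-2,3,3a,9a-tetrahydro-4H-furo[2,3-b]chromene-6-carboxylic acid | COc1cc2c(c(CCCCCCCC#C)c1C(=O)O)C[C@H]1[C@H](C)CO[C@@]1(C)O2 | intermediate
24 | 3-demethyl-3-methylidene-lasiodiplactone A | COc1cc2c(c3c1C(=O)OC(=C)CCCCCCC3)C[C@H]1[C@H](C)CO[C@@]1(C)O2 | intermediate
25 | lasiodiplactone A | COc1cc2c(c3c1C(=O)O[C@H](C)CCCCCCC3)C[C@H]1[C@H](C)CO[C@@]1(C)O2 | target

## Step count and risks

Total step count: 13. Longest linear sequence: 10 steps (steps 1, 2, 3, 6, 7, 8, 10, 11, 12, 13).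

The three steps most likely to fail:

**Step 12 (proposed new method).** Ring closure may lose to intermolecular addition and oligomerisation, the carboxylate may add with anti-Markovnikov regiochemistry, or the catalyst may turn over too slowly at high dilution. The fallback uses known chemistry, sets out from 23 and comes back to the route at 25. Gold-catalysed Markovnikov hydration of the alkyne (Ph3PAuNTf2 2 mol %, dioxane/H2O, 60 °C) should give the methyl ketone (3S,3aS,9aS)-7-methoxy-3,9a-dimethyl-5-(8-oxononyl)-2,3,3a,9a-tetrahydro-4H-furo[2,3-b]chromene-6-carboxylic acid F1. A Prelog-selective alcohol dehydrogenase (NADH cat., 2-propanol, phosphate buffer pH 7, 30 °C) should reduce it to (3S,3aS,9aS)-5-[(8S)-8-hydroxynonyl]-7-methoxy-3,9a-dimethyl-2,3,3a,9a-tetrahydro-4H-furo[2,3-b]chromene-6-carboxylic acid F2. Mitsunobu macrolactonisation (PPh3, DIAD, PhMe, 2 mM, 0 °C to rt) then forms the same O-2–C-3 bond with inversion at C-3 and should give 25 directly.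

**Step 13.** Hydrogen delivery to the two faces of the macrocyclic enol ester may be poorly differentiated, because chelation of the ester carbonyl can be hampered by the ring and the di-ortho-substituted aroyl group. The fallback sets out from 24 and comes back at 25. It gives up catalyst control: hydrogenation with an achiral catalyst (RhCl(PPh3)3 5 mol %, H2 1 atm, benzene/EtOH, rt) should give 25 together with its C-3 epimer, (3S)-3-epi-lasiodiplactone A F3. Because the three ketal stereocentres are fixed, the two are diastereomers and can be separated by preparative HPLC.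

**Step 6.** The dihydrofuran may be lost by isomerisation to the exocyclic enol ether (which would lead to a spiroketal) or by polymerisation, and the facial selectivity of the cycloaddition may be modest. The fallback sets out from 10 and comes back at 13; it builds the ketal stepwise without the dihydrofuran. Compound 10 is quaternised with MeI to 11 as before. The salt is treated at −78 °C with the lithium enolate of (S)-4-methyldihydrofuran-2(3H)-one F4 (2.2 equiv, from the commercial lactone and LiN(iPr)2 in THF). One equivalent releases the o-quinone methide 12, and the second adds to its methylene carbon trans to the ring methyl group to give (3S,4S)-3-(2-hydroxy-4-methoxy-6-methylbenzyl)-4-methyldihydrofuran-2(3H)-one F5. MeLi (3 equiv, THF, −78 °C) should add once to the lactone carbonyl to give the hemiketal (3S,4S)-3-(2-hydroxy-4-methoxy-6-methylbenzyl)-2,4-dimethyloxolan-2-ol F6. TsOH (cat.), CH2Cl2, 4 Å molecular sieves should then close the aryl oxygen onto the oxocarbenium ion to give the cis-fused ketal 13.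

## Further compounds

F1 | step 12 | (3S,3aS,9aS)-7-methoxy-3,9a-dimethyl-5-(8-oxononyl)-2,3,3a,9a-tetrahydro-4H-furo[2,3-b]chromene-6-carboxylic acid | COc1cc2c(c(CCCCCCCC(C)=O)c1C(=O)O)C[C@H]1[C@H](C)CO[C@@]1(C)O2
F2 | step 12 | (3S,3aS,9aS)-5-[(8S)-8-hydroxynonyl]-7-methoxy-3,9a-dimethyl-2,3,3a,9a-tetrahydro-4H-furo[2,3-b]chromene-6-carboxylic acid | COc1cc2c(c(CCCCCCC[C@H](C)O)c1C(=O)O)C[C@H]1[C@H](C)CO[C@@]1(C)O2
F3 | step 13 | (3S)-3-epi-lasiodiplactone A | COc1cc2c(c3c1C(=O)O[C@@H](C)CCCCCCC3)C[C@H]1[C@H](C)CO[C@@]1(C)O2
F4 | step 6 | lithium enolate of (S)-4-methyldihydrofuran-2(3H)-one | [Li+].[O-]C1=C[C@H](C)CO1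
F5 | step 6 | (3S,4S)-3-(2-hydroxy-4-methoxy-6-methylbenzyl)-4-methyldihydrofuran-2(3H)-one | COc1cc(O)c(C[C@H]2[C@H](C)COC2=O)c(C)c1
F6 | step 6 | (3S,4S)-3-(2-hydroxy-4-methoxy-6-methylbenzyl)-2,4-dimethyloxolan-2-ol | COc1cc(O)c(C[C@H]2[C@H](C)COC2(C)O)c(C)c1
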